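Remark on numbering: positions follow germacranolide numbering. C1–C10 are the ring carbons, C11 the lactone α-carbon, C12 the lactone carbonyl, C13 the exocyclic methylene carbon, C14 the hydroxymethyl carbon on C10, C15 the methyl carbon on C4.

## Analysis of the target

The target 39 is a heliangolide-type germacranolide: a ten-membered carbocycle C1–C10 with a cis-fused α-methylene-γ-butyrolactone across C6–C7 (ring oxygen on C6, carbonyl C12, C11=C13), a (Z)-trisubstituted C4=C5 alkene carrying the C15 methyl on C4, and an oxirane spanning C1 and the quaternary C10, which also bears the C14 hydroxymethyl group. Six ring stereocentres (1R, 3S, 6S, 7R, 8R, 10R) and the (R)-2-methylbutanoate on O8 must be controlled. H6 and H7 are cis, the C8 and C10 oxygens are 1,3-syn across the C9 methylene, and C2 and C9 are cis on the oxirane. The C3 oxygen is 1,3-anti to the oxygen that C1 carries before the oxirane is closed. The fragile groups are the α-methylene lactone (a Michael acceptor), the C14–C10–C1 epoxy alcohol array (acid opening, Payne-type migration, transannular attack), the allylic C3 alcohol, the epimerisable α-centre of the ester, and a lactone that can migrate from O6 to a free O8. The difficulty lies in closing a ten-membered ring, in the oxygenated quaternary C10, in a cis-lactone that is less stable than its trans isomer (so C7 must not sit next to a carbonyl under basic conditions for long), and in the (Z) alkene. The strategy rests on one feature: C14, C10 and C1 all carry oxygen and C8 carries oxygen β to C10. C10 can therefore be a ketone flanked by a chelating C1 ether and a non-chelating C14 silyl ether, and the C8(O)–C9–C10(O) unit is a hidden aldol relation inside the ring.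

## Retrosynthetic reasoning

**Late decoration (39 back to 32).** The two silyl ethers of 38 are removed last. The C8 ester is cut to alcohol 36 and acid 37, and the C11=C13 bond of 35 is cut back to the saturated lactone 32 through the Mannich base 33. The α-methylene lactone and the ester α-centre are the groups least tolerant of later chemistry, so they are introduced after every base-mediated step on the ring is done, and C13 before the ester so that no strong base ever meets the acyl stereocentre.

**Oxirane (32 back to 30).** The C1–O bond of the oxirane is cut and the C10–O bond is kept. The forward closure is an intramolecular displacement of a C1 sulfonate (31) by the C10 alkoxide, which inverts C1 and retains C10. The acyclic precursor must therefore carry (1S) and the ring closure must deliver (10R).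

**C8 carbinol (28 back to 26).** The C8–H bond is cut to give the C8 ketone. The forward step is a hydroxyl-directed 1,3-syn reduction that uses the C10 hydroxyl just created.

**Ring closure (26 back to 24), the key disconnection.** The C9–C10 bond is cut. This bond is chosen because it makes the quaternary C10, the hardest centre to set on a preformed ring, in the ring-forming event itself and under the influence of the adjacent C1 ether. C9 is an unfunctionalised methylene, so the nucleophile can be generated regiospecifically from a C9–Br bond by divalent samarium without any enolisation toward C7. Cutting C6–C7 or C7–C8 instead would give up the lactone stereochemistry that acyclic aldol chemistry sets reliably. The open precursor 24 carries C1, C3, C6 and C7 already fixed.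

**Bromomethyl ketone (24 back to 20).** The C10 ketone is traced to the C10 alcohol 23 so that no second ketone is present while C9 is attached. C8–C9 is cut by going back through the diazoketone 22 to the acid 20. This delivers the halogen to C9 without choosing between the enolisable positions C9, C7 and C11.

**Lactone and C6–C7 (20 back to 11 and 14).** The lactone C12–O6 bond and the C6–C7 bond are cut. An anti aldol between the succinyl imide 14 and the (Z)-enal 11 sets C6 and C7 in one step (15). Lactonisation of the anti adduct can only give the cis-lactone (17, 18). The same acid step releases the C10/C14 diol, which is differentiated as 19.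

**The (Z) alkene (11 back to 8).** The C4–C15 bond is cut. Syn addition of a methyl group and hydrogen across the ynoate 8 places C3 and C6 cis by mechanism (9). Adjustment of the oxidation level at C6 gives 10 and 11.

**C3–C4 (8 back to 5 and 6).** The propargylic C3–C4 bond is cut to aldehyde 5 and methyl propiolate 6. The forward alkynylation must create (3S) under catalyst control (7).

**Chiral pool (5 back to 1).** C14, C10, C1, C2 and C3 map onto C5, C4, C3, C2 and C1 of 2-deoxy-D-ribose 1, whose C3 has the configuration needed at C1. The C10 centre of the sugar is lost later on oxidation. Compounds 2, 3 and 4 only differentiate the oxygens.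

**Imide (14 back to 12 and 13).** The N–acyl bond is cut to the oxazolidinone 12 and the half-ester chloride 13 of succinic acid.

## Alternatives that were turned down

**Alternative 1:** The ten-membered ring is obtained by cutting the shared C1–C6 bond of a bicyclic precursor. Dissolving-metal reduction of 2-methylnaphthalene A1 gives an isotetralin, whose central tetrasubstituted alkene is epoxidised. An oxidant then opens that epoxide and cleaves the diol to the dienedione A2, with carbonyls at C1 and C6. In its favour, it is by far the shortest entry to the carbocycle, from a bulk chemical, and both ring alkenes are necessarily cis because they come from six-membered rings. Against it, A2 is achiral, carries two nearly equivalent ketones and two β,γ-alkenes that can move into conjugation or engage in transannular aldol chemistry, and has the methyl-bearing alkene at C3=C4, not C4=C5. C14, C11–C13, five oxygens and all six stereocentres would have to be added to a flexible medium ring with no resident stereocentre to direct them, and the absolute configuration would need a resolution or a catalytic step on a substrate with two similar carbonyls. On ring construction this alternative is clearly stronger. The chosen route offers in its place a ring that is closed with C1, C3, C6 and C7 already set in acyclic intermediates and with C10 set in the closure.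

**Alternative 2:** The C7–C8 and O–C6 bonds are cut together. A nitrile oxide generated at C8 from an aldoxime adds across an (E)-C6=C7 alkene and closes the isoxazoline and the ten-membered carbocycle at once, giving A3. In its favour, two bonds form in one step, the C6/C7 relation follows stereospecifically from the alkene geometry, the C8=N–O–C6 unit is a masked β-hydroxy ketone, the oxirane is carried through under neutral conditions, and no epimerisable C7 ketone exists before the ring is formed. On these points it is as strong as or stronger than the chosen route. Against it, the regiochemistry of a ten-membered intramolecular cycloaddition onto a 1,2-disubstituted alkene is decided by tether strain and not by electronics, the facial selectivity depends on remote centres only, and furoxan dimerisation competes at the low effective molarity of this ring size. The N–O bond must afterwards be cleaved reductively beside an oxirane and an alkene, and the cis-trisubstituted oxirane has to be made enantioselectively at the outset. The chosen route offers a closure that is templated by the metal between two oxygen atoms and whose sense at C10 follows a chelate model.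

**Alternative 3:** The C8–C9 bond is formed and a six-membered ring is opened in a [3,3] shift. The potassium alkoxide of a cis-1,6-dialkenylcyclohexenol, made from a chiral-pool cyclohexenone, undergoes an anionic oxy-Cope rearrangement that expands the ring by four atoms to the enone A4. In its favour, ring expansion avoids the entropic cost of a ten-membered closure altogether, the rearrangement is stereospecific, and it gives the ring-cis C4=C5 alkene directly. As a ring-forming event it is the most dependable of all four strategies. Against it, A4 still lacks the C11–C13 arm at C7, the C6 carbinol, the oxirane and a free C8 oxygen. Alkylation at C7, reduction at C6, face-selective epoxidation of C1=C10 and oxidation of the C8 silane must all be controlled by the conformation of the medium ring, and the rearrangement substrate needs a diastereoselective addition of a functionalised alkenyl metal to a hindered ketone. The chosen route is weaker in the closure itself but leaves only C8 to be set on the ring, and sets it from the C10 hydroxyl that the closure creates.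

Key step: step 17

## Route

Assumptions:
- 2-Deoxy-D-ribose 1 is drawn in its open-chain form.
- (R)-2-Methylbutanoic acid 37 is taken as commercially available.
- The facial senses quoted for steps 5 and 11 are those expected from the accepted models for these reactions.

Step 1
Reactants: 1 2-deoxy-D-ribose
Product: 2 (2R,3S)-4-(1,3-dithian-2-yl)butane-1,2,3-triol
Conditions: HS(CH2)3SH, conc. HCl, 0 °C to rt
Reagents that add atoms: propane-1,3-dithiol, SCCCS
Why: Acid-catalysed dithioacetalisation of the open-chain aldose masks C3 as a dithiane and frees the three chain hydroxyls; both stereocentres come unchanged from the sugar.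

Step 2
Reactants: 2 (2R,3S)-4-(1,3-dithian-2-yl)butane-1,2,3-triol
Product: 3 (1S)-2-(1,3-dithian-2-yl)-1-[(4R)-2,2-dimethyl-1,3-dioxolan-4-yl]ethanol
Conditions: Me2C(OMe)2, PPTS (cat.), acetone, rt
Reagents that add atoms: 2,2-dimethoxypropane, COC(C)(C)OC
Why: Acetonide formation prefers the five-membered ring on the terminal 1,2-diol (C10/C14), which leaves only the C1 hydroxyl free.

Step 3
Reactants: 3 (1S)-2-(1,3-dithian-2-yl)-1-[(4R)-2,2-dimethyl-1,3-dioxolan-4-yl]ethanol
Product: 4 2-{(2S)-2-[(4R)-2,2-dimethyl-1,3-dioxolan-4-yl]-2-[(4-methoxybenzyl)oxy]ethyl}-1,3-dithiane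
Conditions: NaH, PMBCl, Bu4NI (cat.), THF/DMF, 0 °C to rt
Reagents that add atoms: 4-methoxybenzyl chloride, COc1ccc(CCl)cc1
Why: Williamson etherification installs the chelating C1 ether that later directs the ring closure; the dithiane C–H is not acidic enough to interfere.

Step 4
Reactants: 4 2-{(2S)-2-[(4R)-2,2-dimethyl-1,3-dioxolan-4-yl]-2-[(4-methoxybenzyl)oxy]ethyl}-1,3-dithiane
Product: 5 (3S)-3-[(4R)-2,2-dimethyl-1,3-dioxolan-4-yl]-3-[(4-methoxybenzyl)oxy]propanal
Conditions: MeI, CaCO3, MeCN/H2O (9:1), 40 °C
Reagents that add atoms: water, O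
Why: S-Methylation turns the dithiane into a leaving group and hydrolysis releases the C3 aldehyde; the carbonate buffer keeps the acetonide and PMB ether intact and avoids β-elimination of the C1 ether.

Step 5
Reactants: 5 (3S)-3-[(4R)-2,2-dimethyl-1,3-dioxolan-4-yl]-3-[(4-methoxybenzyl)oxy]propanal; 6 methyl propiolate
Product: 7 methyl (4S,6S)-6-[(4R)-2,2-dimethyl-1,3-dioxolan-4-yl]-4-hydroxy-6-[(4-methoxybenzyl)oxy]hex-2-ynoate
Conditions: Me2Zn, (R,R)-ProPhenol (20 mol %), Ph3P=O (40 mol %), PhMe, 4 °C
Reagents that add atoms: none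
Why: Dinuclear zinc–ProPhenol-catalysed alkynylation: the zinc acetylide of 6 adds to the aldehyde, and the (R,R) ligand is expected to deliver it to the Re face, which gives (3S), 1,3-anti to the C1 oxygen. The new centre is set by the catalyst, with the β-ether at most a minor influence.

Step 6
Reactants: 7 methyl (4S,6S)-6-[(4R)-2,2-dimethyl-1,3-dioxolan-4-yl]-4-hydroxy-6-[(4-methoxybenzyl)oxy]hex-2-ynoate
Product: 8 methyl (4S,6S)-4-[(tert-butyldimethylsilyl)oxy]-6-[(4R)-2,2-dimethyl-1,3-dioxolan-4-yl]-6-[(4-methoxybenzyl)oxy]hex-2-ynoate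
Conditions: TBSCl, imidazole, DMF, 0 °C to rt
Reagents that add atoms: tert-butyldimethylsilyl chloride, CC(C)(C)[Si](C)(C)Cl
Why: Standard silylation of the propargylic C3 hydroxyl; the silyl ether also prevents butenolide formation once the (Z)-enoate exists.

Step 7
Reactants: 8 methyl (4S,6S)-4-[(tert-butyldimethylsilyl)oxy]-6-[(4R)-2,2-dimethyl-1,3-dioxolan-4-yl]-6-[(4-methoxybenzyl)oxy]hex-2-ynoate
Product: 9 methyl (2Z,4S,6S)-4-[(tert-butyldimethylsilyl)oxy]-6-[(4R)-2,2-dimethyl-1,3-dioxolan-4-yl]-6-[(4-methoxybenzyl)oxy]-3-methylhex-2-enoate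
Conditions: Me2CuLi (from CuI and MeLi), THF, −78 °C; MeOH then aq. NH4Cl at −78 °C
Reagents that add atoms: lithium dimethylcuprate, [Li+].C[Cu-]C
Why: Syn carbocupration of the ynoate puts the methyl group on C4 and copper on C5. Protonation with retention at −78 °C, before the alkenylcuprate can isomerise through its allenolate, leaves C3 and C6 cis, which is the (Z) geometry of the target.

Step 8
Reactants: 9 methyl (2Z,4S,6S)-4-[(tert-butyldimethylsilyl)oxy]-6-[(4R)-2,2-dimethyl-1,3-dioxolan-4-yl]-6-[(4-methoxybenzyl)oxy]-3-methylhex-2-enoate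
Product: 10 (2Z,4S,6S)-4-[(tert-butyldimethylsilyl)oxy]-6-[(4R)-2,2-dimethyl-1,3-dioxolan-4-yl]-6-[(4-methoxybenzyl)oxy]-3-methylhex-2-en-1-ol
Conditions: iBu2AlH, CH2Cl2, −78 °C; aq. potassium sodium tartrate
Reagents that add atoms: none
Why: 1,2-Reduction of the enoate to the allylic alcohol by the aluminium hydride; no conjugate reduction is expected at low temperature and the alkene geometry is untouched.

Step 9
Reactants: 10 (2Z,4S,6S)-4-[(tert-butyldimethylsilyl)oxy]-6-[(4R)-2,2-dimethyl-1,3-dioxolan-4-yl]-6-[(4-methoxybenzyl)oxy]-3-methylhex-2-en-1-ol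
Product: 11 (2Z,4S,6S)-4-[(tert-butyldimethylsilyl)oxy]-6-[(4R)-2,2-dimethyl-1,3-dioxolan-4-yl]-6-[(4-methoxybenzyl)oxy]-3-methylhex-2-enal
Conditions: MnO2, CH2Cl2, rt
Reagents that add atoms: none
Why: Neutral heterogeneous oxidation of the allylic alcohol gives the (Z)-enal without acid or base that could isomerise it; the enal is used directly.

Step 10
Reactants: 12 (4R)-4-benzyl-1,3-oxazolidin-2-one; 13 methyl 4-chloro-4-oxobutanoate
Product: 14 methyl 4-[(4R)-4-benzyl-2-oxo-1,3-oxazolidin-3-yl]-4-oxobutanoate
Conditions: n-BuLi, THF, −78 °C; then 13, −78 to 0 °C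
Reagents that add atoms: none
Why: N-Acylation of the lithiated oxazolidinone with the acid chloride gives the succinyl imide, in which only the imide α-methylene (the future C7) is readily enolised.

Step 11
Reactants: 11 (2Z,4S,6S)-4-[(tert-butyldimethylsilyl)oxy]-6-[(4R)-2,2-dimethyl-1,3-dioxolan-4-yl]-6-[(4-methoxybenzyl)oxy]-3-methylhex-2-enal; 14 methyl 4-[(4R)-4-benzyl-2-oxo-1,3-oxazolidin-3-yl]-4-oxobutanoate
Product: 15 (6S,7S) anti-aldol adduct as its C6 trimethylsilyl ether (C8 imide of 12; C12 methyl ester; C3 OTBS; C1 OPMB; C10/C14 acetonide)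
Conditions: MgCl2 (20 mol %), Et3N, Me3SiCl, EtOAc, rt
Reagents that add atoms: chlorotrimethylsilane, C[Si](C)(C)Cl
Why: MgCl2-catalysed direct anti-aldol of an N-acyloxazolidinone with an unsaturated aldehyde (Evans-type). The magnesium-chelated (Z)-enolate should be attacked on the face away from the benzyl group through a boat-like transition state, which gives (7S) and, by the anti relation, (6S); silylation of the aldolate drives turnover.

Step 12
Reactants: 15 (6S,7S) anti-aldol adduct as its C6 trimethylsilyl ether
Product: 18 (6S,7S) cis-lactone imide with free C10 and C14 hydroxyls (C3 OTBS; C1 OPMB), via C6 alcohol 16 (not isolated), via lactone acetonide 17 (not isolated)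
Conditions: PPTS, MeOH, rt to 40 °C
Reagents that add atoms: none
Why: Mild acid methanolysis removes the trimethylsilyl ether and the terminal acetonide, and the freed C6 hydroxyl closes onto the C12 methyl ester (5-exo-trig lactonisation). An anti adduct can only give the cis-lactone; the secondary allylic TBS ether and the PMB ether are expected to survive PPTS.

Step 13
Reactants: 18 (6S,7S) cis-lactone imide with free C10 and C14 hydroxyls
Product: 19 cis-lactone imide with C14 OTBS and free (10R) hydroxyl
Conditions: TBSCl, imidazole, CH2Cl2, 0 °C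
Reagents that add atoms: tert-butyldimethylsilyl chloride, CC(C)(C)[Si](C)(C)Cl
Why: Silylation of the primary hydroxyl in preference to the secondary one puts the bulky, non-chelating silyl ether on C14 before any base-sensitive group is present.

Step 14
Reactants: 19 cis-lactone imide with C14 OTBS and free (10R) hydroxyl
Product: 20 (2S,3S)-2-[(1Z,3S,5S,6R)-3,7-bis(tert-butyldimethylsilyloxy)-6-hydroxy-5-(4-methoxybenzyloxy)-2-methylhept-1-enyl]-5-oxooxolane-3-carboxylic acid
Conditions: LiOH, H2O2, THF/H2O, 0 °C; Na2SO3; 1 M HCl to pH 3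
Reagents that add atoms: lithium hydroperoxide (from LiOH and H2O2), [Li+].[O-]O
Why: Hydroperoxide attacks the exocyclic imide carbonyl and releases the auxiliary. Any lactone opening is reversed on acidification because the γ-hydroxy acid recloses, and a carboxylate at C8 does not allow epimerisation at C7.

Step 15
Reactants: 20 the C8 carboxylic acid
Product: 23 cis-lactone C8 bromomethyl ketone with free (10R) hydroxyl, via mixed anhydride 21 (not isolated), via diazoketone 22 (not isolated)
Conditions: ClCO2iBu, N-methylmorpholine, THF, −20 °C; CH2N2, Et2O, −20 to 0 °C; N2 purge; 48% aq. HBr (1.1 equiv), −20 °C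
Reagents that add atoms: diazomethane, C=[N+]=[N-]; hydrogen bromide, Br
Why: Mixed-anhydride activation and acylation of diazomethane (first stage of the Arndt–Eistert sequence) give the diazoketone; protonation at carbon and displacement of dinitrogen by bromide give the bromomethyl ketone. Bromine reaches C9 without any enolisation, and a short exposure to one equivalent of acid at low temperature should spare the silyl and PMB ethers.

Step 16
Reactants: 23 cis-lactone C8 bromomethyl ketone with free (10R) hydroxyl
Product: 24 (1S,3S,6S,7S) cis-lactone C8 bromomethyl ketone with the C1-OPMB C10 ketone and C14 OTBS (key-step precursor)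
Conditions: Dess–Martin periodinane, NaHCO3, CH2Cl2, 0 °C to rt
Reagents that add atoms: none
Why: Dess–Martin oxidation of the secondary C10 alcohol under buffered, essentially neutral conditions, so that neither C7 (β to the lactone oxygen) nor C1 is epimerised and the bromoketone is not touched.

Step 17
Reactants: 24 (1S,3S,6S,7S) cis-lactone C8 bromomethyl ketone with the C1-OPMB C10 ketone
Product: 26 (1S,3S,6S,7S,10R) ten-membered C10 tertiary carbinol with C8 ketone (C1 OPMB; C3 OTBS; C14 OTBS; cis-lactone), via samarium enolate 25 (not isolated)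
Conditions: SmI2 (2.5 equiv, 0.1 M in THF), THF, −78 °C; 24 added over 4 h to a final 0.002 M; aq. NH4Cl at −78 °C
Reagents that add atoms: none
Why: Two single-electron transfers from divalent samarium cleave the C9–Br bond and give the trivalent samarium enolate 25 of the C8 ketone, fixed on the C9 side because it is formed from the halide and not by deprotonation. The oxophilic metal then binds the C10 carbonyl and the C1 PMB ether oxygen in a five-membered chelate, and C9 adds to C10 (an intramolecular Reformatsky-type aldol). The closest known reaction type is the SmI2-mediated intramolecular Reformatsky closure of medium and large rings from α-halo carbonyl compounds, combined here with chelation-controlled addition to an α-alkoxy ketone. The ten-membered ring closes in a 10-exo-trig mode with respect to the C10 carbonyl (enolendo with respect to the enolate). The new centre C10 is controlled by the (1S) ether: in the chelate C2 shields one face, so C9 should arrive anti to C2 and give (10R). The bulky C14 silyl ether does not compete as a chelating group. The step needs C–Br reduction to be faster than reductive cleavage of the α-alkoxy ketone (no proton source or cosolvent, low temperature, substrate kept dilute) and ring closure to be faster than intermolecular aldol or proton transfer (slow addition, metal template). The neutral conditions should leave C7 and the lactone C6–O bond untouched.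

Step 18
Reactants: 26 (1S,3S,6S,7S,10R) ten-membered C10 tertiary carbinol with C8 ketone
Product: 28 (8R) 8,10-syn diol (other centres as in 26), via diethylborinate 27 (not isolated)
Conditions: Et2BOMe, THF/MeOH (4:1), −78 °C; NaBH4; AcOH; MeOH co-evaporation
Reagents that add atoms: none
Why: Narasaka–Prasad reduction: the C10 borinate chelates the C8 carbonyl in a six-membered half-chair and external hydride attacks axially, which should give the 1,3-syn diol and therefore (8R). The lactone is inert to NaBH4 at −78 °C.

Step 19
Reactants: 28 (8R) 8,10-syn diol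
Product: 29 C8 triethylsilyl ether with free tertiary C10 hydroxyl
Conditions: Et3SiCl, imidazole, CH2Cl2, 0 °C
Reagents that add atoms: chlorotriethylsilane, CC[Si](CC)(CC)Cl
Why: The secondary C8 hydroxyl is silylated while the tertiary C10 hydroxyl is not. A silyl group more labile than TBS is chosen so that O8 can be freed alone later, and prompt protection also prevents migration of the lactone from O6 to O8.

Step 20
Reactants: 29 C8 triethylsilyl ether with free tertiary C10 hydroxyl
Product: 30 (1S,10R) C1,C10-diol (C8 OTES; C3 OTBS; C14 OTBS)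
Conditions: DDQ, CH2Cl2/pH 7 buffer (10:1), 0 °C
Reagents that add atoms: none
Why: Oxidative cleavage of the PMB ether by hydride abstraction and hydrolysis of the oxocarbenium ion; water is kept present so that the neighbouring C10 hydroxyl does not trap the ion as an acetal.

Step 21
Reactants: 30 (1S,10R) C1,C10-diol
Product: 32 (1R,10R) C1–C10 oxirane (C8 OTES; C3 OTBS; C14 OTBS; saturated cis-lactone), via C1 mesylate 31 (not isolated)
Conditions: MsCl, Et3N, CH2Cl2, −20 °C; then K2CO3, MeOH, 0 °C to rt
Reagents that add atoms: none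
Why: Only the secondary C1 hydroxyl is sulfonylated; the C10 alkoxide then displaces the mesylate in a 3-exo-tet Williamson closure with inversion at C1 and retention at C10. This converts (1S,10R) into the (1R,10R) oxirane with C2 and C9 cis; the closure needs the C10–O and C1–OMs bonds anti-periplanar, which the flexible ring should allow.

Step 22
Reactants: 32 (1R,10R) C1–C10 oxirane
Product: 33 C11 dimethylaminomethyl lactone (C11 configuration not defined)
Conditions: LiN(iPr)2, THF, −78 °C; CH2=NMe2+ I−, −78 to 0 °C
Reagents that add atoms: N,N-dimethylmethyleneiminium iodide, C=[N+](C)C.[I-]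
Why: Mannich reaction of the lactone lithium enolate with the preformed iminium salt; C11 is the only acidic position and has no leaving group β to it, and the new centre is removed in the next step.

Step 23
Reactants: 33 C11 dimethylaminomethyl lactone
Product: 35 α-methylene lactone (C8 OTES; C3 OTBS; C14 OTBS; oxirane), via ammonium iodide 34 (not isolated)
Conditions: MeI, CH2Cl2/MeOH, rt; then aq. NaHCO3, rt
Reagents that add atoms: none
Why: Quaternisation of the amine followed by mild base-induced β-elimination of trimethylamine (Hofmann-type) forms C11=C13 without exposing the oxirane to strong base.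

Step 24
Reactants: 35 α-methylene lactone
Product: 36 C8 alcohol (C3 OTBS; C14 OTBS)
Conditions: HF·pyridine, pyridine, THF, 0 °C
Reagents that add atoms: none
Why: Buffered fluoride cleaves the triethylsilyl ether much faster than the hindered primary and the secondary TBS ethers, and the buffered medium should not open the oxirane.

Step 25
Reactants: 36 C8 alcohol; 37 (R)-2-methylbutanoic acid
Product: 38 C8 (R)-2-methylbutanoate with C3 and C14 TBS ethers
Conditions: EDC·HCl, DMAP (0.2 equiv), CH2Cl2, 0 °C to rt
Reagents that add atoms: none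
Why: Steglich esterification of the only free hydroxyl; carbodiimide activation with a catalytic amount of DMAP avoids ketene formation and so keeps the α-centre of the acid intact.

Step 26
Reactants: 38 C8 (R)-2-methylbutanoate with C3 and C14 TBS ethers
Product: 39 the target
Conditions: HF·pyridine, THF, 0 °C to rt
Reagents that add atoms: none
Why: Global desilylation under mildly acidic fluoride conditions that tolerate the α-methylene lactone, the ester and the trisubstituted oxirane; no base is present that could trigger epoxide migration or acyl transfer.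

## Compound list

1 | 2-deoxy-D-ribose (open-chain form) | O=CC[C@H](O)[C@H](O)CO | starting material
2 | (2R,3S)-4-(1,3-dithian-2-yl)butane-1,2,3-triol | C1CSC(SC1)C[C@H](O)[C@H](O)CO | intermediate
3 | (1S)-2-(1,3-dithian-2-yl)-1-[(4R)-2,2-dimethyl-1,3-dioxolan-4-yl]ethanol | C1CSC(SC1)C[C@H](O)[C@H]2COC(C)(C)O2 | intermediate
4 | 2-{(2S)-2-[(4R)-2,2-dimethyl-1,3-dioxolan-4-yl]-2-[(4-methoxybenzyl)oxy]ethyl}-1,3-dithiane | C1CSC(SC1)C[C@H](OCc2ccc(OC)cc2)[C@H]3COC(C)(C)O3 | intermediate
5 | (3S)-3-[(4R)-2,2-dimethyl-1,3-dioxolan-4-yl]-3-[(4-methoxybenzyl)oxy]propanal | O=CC[C@H](OCc1ccc(OC)cc1)[C@H]2COC(C)(C)O2 | intermediate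
6 | methyl propiolate | C#CC(=O)OC | starting material
7 | methyl (4S,6S)-6-[(4R)-2,2-dimethyl-1,3-dioxolan-4-yl]-4-hydroxy-6-[(4-methoxybenzyl)oxy]hex-2-ynoate | COC(=O)C#C[C@@H](O)C[C@H](OCc1ccc(OC)cc1)[C@H]2COC(C)(C)O2 | intermediate
8 | methyl (4S,6S)-4-[(tert-butyldimethylsilyl)oxy]-6-[(4R)-2,2-dimethyl-1,3-dioxolan-4-yl]-6-[(4-methoxybenzyl)oxy]hex-2-ynoate | COC(=O)C#C[C@@H](O[Si](C)(C)C(C)(C)C)C[C@H](OCc1ccc(OC)cc1)[C@H]2COC(C)(C)O2 | intermediate
9 | methyl (2Z,4S,6S)-4-[(tert-butyldimethylsilyl)oxy]-6-[(4R)-2,2-dimethyl-1,3-dioxolan-4-yl]-6-[(4-methoxybenzyl)oxy]-3-methylhex-2-enoate | COC(=O)/C=C(/C)[C@@H](O[Si](C)(C)C(C)(C)C)C[C@H](OCc1ccc(OC)cc1)[C@H]2COC(C)(C)O2 | intermediate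
10 | (2Z,4S,6S)-4-[(tert-butyldimethylsilyl)oxy]-6-[(4R)-2,2-dimethyl-1,3-dioxolan-4-yl]-6-[(4-methoxybenzyl)oxy]-3-methylhex-2-en-1-ol | OC/C=C(/C)[C@@H](O[Si](C)(C)C(C)(C)C)C[C@H](OCc1ccc(OC)cc1)[C@H]2COC(C)(C)O2 | intermediate
11 | (2Z,4S,6S)-4-[(tert-butyldimethylsilyl)oxy]-6-[(4R)-2,2-dimethyl-1,3-dioxolan-4-yl]-6-[(4-methoxybenzyl)oxy]-3-methylhex-2-enal | O=C/C=C(/C)[C@@H](O[Si](C)(C)C(C)(C)C)C[C@H](OCc1ccc(OC)cc1)[C@H]2COC(C)(C)O2 | intermediate
12 | (4R)-4-benzyl-1,3-oxazolidin-2-one | O=C1N[C@H](Cc2ccccc2)CO1 | starting material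
13 | methyl 4-chloro-4-oxobutanoate | COC(=O)CCC(Cl)=O | starting material
14 | methyl 4-[(4R)-4-benzyl-2-oxo-1,3-oxazolidin-3-yl]-4-oxobutanoate | COC(=O)CCC(=O)N1[C@H](Cc2ccccc2)COC1=O | intermediate
15 | methyl (3S,4S,5Z,7S,9S)-3-{[(4R)-4-benzyl-2-oxo-1,3-oxazolidin-3-yl]carbonyl}-7-(tert-butyldimethylsilyloxy)-9-[(4R)-2,2-dimethyl-1,3-dioxolan-4-yl]-9-(4-methoxybenzyloxy)-6-methyl-4-(trimethylsilyloxy)non-5-enoate (anti-aldol silyl ether) | COC(=O)C[C@H](C(=O)N1[C@H](Cc2ccccc2)COC1=O)[C@@H](O[Si](C)(C)C)/C=C(/C)[C@@H](O[Si](C)(C)C(C)(C)C)C[C@H](OCc3ccc(OC)cc3)[C@H]4COC(C)(C)O4 | intermediate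
16 | C6 alcohol of 15 (4-hydroxy in place of 4-trimethylsilyloxy) | COC(=O)C[C@H](C(=O)N1[C@H](Cc2ccccc2)COC1=O)[C@@H](O)/C=C(/C)[C@@H](O[Si](C)(C)C(C)(C)C)C[C@H](OCc3ccc(OC)cc3)[C@H]4COC(C)(C)O4 | intermediate (not isolated)
17 | (6S,7S) cis-lactone imide with C10/C14 acetonide | O=C1OC[C@@H](Cc2ccccc2)N1C(=O)[C@H]3CC(=O)O[C@H]3/C=C(/C)[C@@H](O[Si](C)(C)C(C)(C)C)C[C@H](OCc4ccc(OC)cc4)[C@H]5COC(C)(C)O5 | intermediate (not isolated)
18 | (6S,7S) cis-lactone imide with free C10 and C14 hydroxyls | O=C1OC[C@@H](Cc2ccccc2)N1C(=O)[C@H]3CC(=O)O[C@H]3/C=C(/C)[C@@H](O[Si](C)(C)C(C)(C)C)C[C@H](OCc4ccc(OC)cc4)[C@H](O)CO | intermediate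
19 | cis-lactone imide with C14 OTBS and free (10R) hydroxyl | O=C1OC[C@@H](Cc2ccccc2)N1C(=O)[C@H]3CC(=O)O[C@H]3/C=C(/C)[C@@H](O[Si](C)(C)C(C)(C)C)C[C@H](OCc4ccc(OC)cc4)[C@H](O)CO[Si](C)(C)C(C)(C)C | intermediate
20 | (2S,3S)-2-[(1Z,3S,5S,6R)-3,7-bis(tert-butyldimethylsilyloxy)-6-hydroxy-5-(4-methoxybenzyloxy)-2-methylhept-1-enyl]-5-oxooxolane-3-carboxylic acid | OC(=O)[C@H]1CC(=O)O[C@H]1/C=C(/C)[C@@H](O[Si](C)(C)C(C)(C)C)C[C@H](OCc2ccc(OC)cc2)[C@H](O)CO[Si](C)(C)C(C)(C)C | intermediate
21 | isobutyl carbonic mixed anhydride of 20 | CC(C)COC(=O)OC(=O)[C@H]1CC(=O)O[C@H]1/C=C(/C)[C@@H](O[Si](C)(C)C(C)(C)C)C[C@H](OCc2ccc(OC)cc2)[C@H](O)CO[Si](C)(C)C(C)(C)C | intermediate (not isolated)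
22 | C8 diazomethyl ketone | [N-]=[N+]=CC(=O)[C@H]1CC(=O)O[C@H]1/C=C(/C)[C@@H](O[Si](C)(C)C(C)(C)C)C[C@H](OCc2ccc(OC)cc2)[C@H](O)CO[Si](C)(C)C(C)(C)C | intermediate (not isolated)
23 | cis-lactone C8 bromomethyl ketone with free (10R) hydroxyl | BrCC(=O)[C@H]1CC(=O)O[C@H]1/C=C(/C)[C@@H](O[Si](C)(C)C(C)(C)C)C[C@H](OCc2ccc(OC)cc2)[C@H](O)CO[Si](C)(C)C(C)(C)C | intermediate
24 | (1S,3S,6S,7S) cis-lactone C8 bromomethyl ketone with the C1-OPMB C10 ketone and C14 OTBS (key-step precursor) | BrCC(=O)[C@H]1CC(=O)O[C@H]1/C=C(/C)[C@@H](O[Si](C)(C)C(C)(C)C)C[C@H](OCc2ccc(OC)cc2)C(=O)CO[Si](C)(C)C(C)(C)C | intermediate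
25 | trivalent samarium enolate of the C8 ketone (C9=C8–O–SmI2) | C=C(O[Sm](I)I)[C@H]1CC(=O)O[C@H]1/C=C(/C)[C@@H](O[Si](C)(C)C(C)(C)C)C[C@H](OCc2ccc(OC)cc2)C(=O)CO[Si](C)(C)C(C)(C)C | intermediate (not isolated)
26 | (1S,3S,6S,7S,10R) ten-membered C10 tertiary carbinol with C8 ketone (key-step product) | C1C(=O)O[C@H]2/C=C(/C)[C@@H](O[Si](C)(C)C(C)(C)C)C[C@H](OCc3ccc(OC)cc3)[C@](O)(CO[Si](C)(C)C(C)(C)C)CC(=O)[C@@H]12 | intermediate
27 | C10 diethylborinate of 26 | C1C(=O)O[C@H]2/C=C(/C)[C@@H](O[Si](C)(C)C(C)(C)C)C[C@H](OCc3ccc(OC)cc3)[C@](OB(CC)CC)(CO[Si](C)(C)C(C)(C)C)CC(=O)[C@@H]12 | intermediate (not isolated)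
28 | (8R) 8,10-syn diol | C1C(=O)O[C@H]2/C=C(/C)[C@@H](O[Si](C)(C)C(C)(C)C)C[C@H](OCc3ccc(OC)cc3)[C@](O)(CO[Si](C)(C)C(C)(C)C)C[C@@H](O)[C@@H]12 | intermediate
29 | C8 triethylsilyl ether with free C10 hydroxyl | C1C(=O)O[C@H]2/C=C(/C)[C@@H](O[Si](C)(C)C(C)(C)C)C[C@H](OCc3ccc(OC)cc3)[C@](O)(CO[Si](C)(C)C(C)(C)C)C[C@@H](O[Si](CC)(CC)CC)[C@@H]12 | intermediate
30 | (1S,10R) C1,C10-diol | C1C(=O)O[C@H]2/C=C(/C)[C@@H](O[Si](C)(C)C(C)(C)C)C[C@H](O)[C@](O)(CO[Si](C)(C)C(C)(C)C)C[C@@H](O[Si](CC)(CC)CC)[C@@H]12 | intermediate
31 | C1 mesylate of 30 | C1C(=O)O[C@H]2/C=C(/C)[C@@H](O[Si](C)(C)C(C)(C)C)C[C@H](OS(C)(=O)=O)[C@](O)(CO[Si](C)(C)C(C)(C)C)C[C@@H](O[Si](CC)(CC)CC)[C@@H]12 | intermediate (not isolated)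
32 | (1R,10R) C1–C10 oxirane with saturated cis-lactone | C1C(=O)O[C@H]2/C=C(/C)[C@@H](O[Si](C)(C)C(C)(C)C)C[C@H]3O[C@@]3(CO[Si](C)(C)C(C)(C)C)C[C@@H](O[Si](CC)(CC)CC)[C@@H]12 | intermediate
33 | C11 dimethylaminomethyl lactone | CN(C)CC1C(=O)O[C@H]2/C=C(/C)[C@@H](O[Si](C)(C)C(C)(C)C)C[C@H]3O[C@@]3(CO[Si](C)(C)C(C)(C)C)C[C@@H](O[Si](CC)(CC)CC)[C@@H]12 | intermediate
34 | C11 trimethylammoniomethyl lactone iodide | C[N+](C)(C)CC1C(=O)O[C@H]2/C=C(/C)[C@@H](O[Si](C)(C)C(C)(C)C)C[C@H]3O[C@@]3(CO[Si](C)(C)C(C)(C)C)C[C@@H](O[Si](CC)(CC)CC)[C@@H]12.[I-] | intermediate (not isolated)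
35 | α-methylene lactone with C8 OTES | C=C1C(=O)O[C@H]2/C=C(/C)[C@@H](O[Si](C)(C)C(C)(C)C)C[C@H]3O[C@@]3(CO[Si](C)(C)C(C)(C)C)C[C@@H](O[Si](CC)(CC)CC)[C@@H]12 | intermediate
36 | α-methylene lactone C8 alcohol | C=C1C(=O)O[C@H]2/C=C(/C)[C@@H](O[Si](C)(C)C(C)(C)C)C[C@H]3O[C@@]3(CO[Si](C)(C)C(C)(C)C)C[C@@H](O)[C@@H]12 | intermediate
37 | (R)-2-methylbutanoic acid | CC[C@@H](C)C(=O)O | starting material
38 | C8 (R)-2-methylbutanoate with C3 and C14 TBS ethers | C=C1C(=O)O[C@H]2/C=C(/C)[C@@H](O[Si](C)(C)C(C)(C)C)C[C@H]3O[C@@]3(CO[Si](C)(C)C(C)(C)C)C[C@@H](OC(=O)[C@H](C)CC)[C@@H]12 | intermediate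
39 | CNP0356520.2 | C=C1C(=O)O[C@H]2/C=C(/C)[C@@H](O)C[C@H]3O[C@@]3(CO)C[C@@H](OC(=O)[C@H](C)CC)[C@@H]12 | target

## Step count and least certain steps

Total step count: 26. Longest linear sequence: 25 steps (steps 1–9 and 11–26; step 10 is the side branch).

**Step 17 (key step).**
- What may go wrong: ten-membered closure is slow, so the samarium enolate may be quenched by proton transfer before it adds, or the α-alkoxy C10 ketone may be reductively cleaved by the excess reductant. The tether from C2, and not the chelate, may also decide which ketone face is reached, which would erode the C10 selectivity.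
- Fallback: from 24, form the same bond as a Lewis-acid aldol. Reductive silylation of the bromoketone (Zn, Me3SiCl) gives the regiodefined trimethylsilyl enol ether F1 without reducing the C10 ketone. A chelating Lewis acid (MgBr2·OEt2, CH2Cl2, −78 °C, high dilution) then activates the C10 carbonyl through the C1 ether for an intramolecular Mukaiyama aldol. Aqueous work-up returns the route at 26.

**Step 11.**
- What may go wrong: the (Z)-enal may lose its geometry under the amine and silyl chloride through reversible dienolate formation, the β,β-disubstituted enal may add slowly, and the anti or facial selectivity may be incomplete.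
- Fallback: from 11, set C6 and C7 in two separate steps. An acetate aldol with doubly deprotonated (R)-2-hydroxy-1,2,2-triphenylethyl acetate gives the β-hydroxy ester F2, and methanolysis (NaOMe, MeOH) gives the methyl ester F3. Fráter–Seebach alkylation of its dianion (LiN(iPr)2, then methyl bromoacetate) gives the anti hydroxy diester F4. PPTS in MeOH then gives the cis-lactone diol ester F5, and TBSCl with imidazole gives the C14 silyl ether F6. Hydrolysis with LiOH and acidification, on which the γ-hydroxy acid recloses, returns the route at 20.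

**Step 18.**
- What may go wrong: hydride delivery may show poor facial selectivity, because the tertiary C10 centre places a substituent 1,3-diaxial to the incoming hydride in the boron chelate and the ring conformation may then decide the face.
- Fallback: from 26, set C8 by inversion. Hydroxyl-delivered reduction with Me4NBH(OAc)3 is expected to give the 1,3-anti diol F7 (the C8 epimer). Mitsunobu esterification with 4-nitrobenzoic acid inverts C8 to the ester F8, and brief treatment with K2CO3 in MeOH at 0 °C returns the route at 28.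

**Step 5.**
- What may go wrong: the resident β-ether may erode the catalyst-controlled facial selectivity, and the basic zinc species may cause β-elimination of the ether from the aldehyde.
- Fallback: from 5, add the lithium acetylide of 6 (LiN(SiMe3)2, −78 °C) to give the alcohol F9 as a C3 epimer mixture, oxidise it with Dess–Martin periodinane to the ynone F10, and reduce that with (S)-Alpine-Borane (Midland reduction), whose sense for alkynyl ketones gives the (S) carbinol. The route is rejoined at 7.

**Step 22.**
- What may go wrong: the lithium enolate may attack the oxirane across the ring, or aminomethylation may be incomplete on the hindered face of the cis-fused lactone.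
- Fallback: from 32, avoid the enolate. Heating with tert-butoxybis(dimethylamino)methane gives the enaminolactone F11, and reduction with iBu2AlH at −78 °C followed by elimination of dimethylamine on silica gel returns the route at 35, bypassing 33 and 34.

## Further compounds

F1 | step 17 | trimethylsilyl enol ether of the C8 ketone (C9=C8–OSiMe3) with the C10 ketone intact | C=C(O[Si](C)(C)C)[C@H]1CC(=O)O[C@H]1/C=C(/C)[C@@H](O[Si](C)(C)C(C)(C)C)C[C@H](OCc2ccc(OC)cc2)C(=O)CO[Si](C)(C)C(C)(C)C
F2 | step 11 | (R)-2-hydroxy-1,2,2-triphenylethyl (6R) β-hydroxy ester from the acetate aldol with 11 | O=C(C[C@@H](O)/C=C(/C)[C@@H](O[Si](C)(C)C(C)(C)C)C[C@H](OCc1ccc(OC)cc1)[C@H]2COC(C)(C)O2)O[C@H](c3ccccc3)C(O)(c4ccccc4)c5ccccc5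
F3 | step 11 | methyl (6R) β-hydroxy ester | COC(=O)C[C@@H](O)/C=C(/C)[C@@H](O[Si](C)(C)C(C)(C)C)C[C@H](OCc1ccc(OC)cc1)[C@H]2COC(C)(C)O2
F4 | step 11 | anti hydroxy diester (dimethyl succinate with C6 hydroxyl) | COC(=O)C[C@H](C(=O)OC)[C@@H](O)/C=C(/C)[C@@H](O[Si](C)(C)C(C)(C)C)C[C@H](OCc1ccc(OC)cc1)[C@H]2COC(C)(C)O2
F5 | step 11 | cis-lactone C8 methyl ester with free C10 and C14 hydroxyls | COC(=O)[C@H]1CC(=O)O[C@H]1/C=C(/C)[C@@H](O[Si](C)(C)C(C)(C)C)C[C@H](OCc2ccc(OC)cc2)[C@H](O)CO
F6 | step 11 | cis-lactone C8 methyl ester with C14 OTBS | COC(=O)[C@H]1CC(=O)O[C@H]1/C=C(/C)[C@@H](O[Si](C)(C)C(C)(C)C)C[C@H](OCc2ccc(OC)cc2)[C@H](O)CO[Si](C)(C)C(C)(C)C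
F7 | step 18 | (8S) 8,10-anti diol (C8 epimer of 28) | C1C(=O)O[C@H]2/C=C(/C)[C@@H](O[Si](C)(C)C(C)(C)C)C[C@H](OCc3ccc(OC)cc3)[C@](O)(CO[Si](C)(C)C(C)(C)C)C[C@H](O)[C@@H]12
F8 | step 18 | C8 4-nitrobenzoate with the natural C8 configuration | C1C(=O)O[C@H]2/C=C(/C)[C@@H](O[Si](C)(C)C(C)(C)C)C[C@H](OCc3ccc(OC)cc3)[C@](O)(CO[Si](C)(C)C(C)(C)C)C[C@@H](OC(=O)c4ccc(cc4)[N+](=O)[O-])[C@@H]12
F9 | step 5 | methyl 4-hydroxy ynoate as a C3 epimer mixture | COC(=O)C#CC(O)C[C@H](OCc1ccc(OC)cc1)[C@H]2COC(C)(C)O2
F10 | step 5 | methyl 4-oxo ynoate (C3 ketone) | COC(=O)C#CC(=O)C[C@H](OCc1ccc(OC)cc1)[C@H]2COC(C)(C)O2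
F11 | step 22 | C11 dimethylaminomethylene lactone | CN(C)C=C1C(=O)O[C@H]2/C=C(/C)[C@@H](O[Si](C)(C)C(C)(C)C)C[C@H]3O[C@@]3(CO[Si](C)(C)C(C)(C)C)C[C@@H](O[Si](CC)(CC)CC)[C@@H]12
A1 | alternative 1 | 2-methylnaphthalene | Cc1ccc2ccccc2c1
A2 | alternative 1 | (3Z,8Z)-3-methylcyclodeca-3,8-diene-1,6-dione | O=C1C/C=C(/C)CC(=O)C/C=C\C1
A3 | alternative 2 | ten-membered carbocycle bridged by the C8=N–O–C6 isoxazoline | COC(=O)C[C@H]1[C@@H]2/C=C(/C)[C@@H](O[Si](C)(C)C(C)(C)C)C[C@H]3O[C@@]3(CO[Si](C)(C)C(C)(C)C)CC1=NO2
A4 | alternative 3 | ten-membered C6 enone with ring-cis C4=C5 and C1=C10 and the C8 silane | O=C1/C=C(/C)[C@@H](O[Si](C)(C)C(C)(C)C)C/C=C(/CO[Si](C)(C)C(C)(C)C)C[C@@H]([Si](C)(C)Cc2ccccc2)C1
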